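**Retrosynthetic overview**
1. Target 32 comes from imide 27 by auxiliary cleavage, unmasking and oxidation of the benzylic carbon, and final MOM hydrolysis.
2. The C2 stereocenter and the C2–C3 bond of 27 come from an intermolecular Evans syn-aldol of aldehyde 21 with propionyl oxazolidinone 22, followed by Barton–McCombie removal of the C3 hydroxyl.
3. Aldehyde 21 comes from arene 15 by MOM-directed ortho-lithiation/formylation, reduction, silylation and acetal hydrolysis.
4. Arene 15 comes from aryl bromide 12 (from benzene-1,2,4-triol) and allylic bromide 9 (from (2E,6E)-farnesol by terminal bromohydrin/epoxide/periodic acid degradation) through an arylcopper allylation.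
5. No ring is built: the benzene ring is bought as benzene-1,2,4-triol and the oxazolidinone ring is a bought auxiliary.

Assumption: commercial (2E,6E)-farnesol of high isomeric purity is used, so both E-alkenes of the target are carried in from the start.

**Step 1**
Reactants: 1 (2E,6E)-farnesol
Product: 2 tert-butyl(diphenyl){[(2E,6E)-3,7,11-trimethyldodeca-2,6,10-trien-1-yl]oxy}silane
Conditions: TBDPSCl, imidazole, DMF, 0 °C → rt
Reagents that add atoms: tert-butyl(chloro)diphenylsilane, CC(C)(C)[Si](Cl)(c1ccccc1)c1ccccc1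
Why: Silyl ether protection of an unhindered primary allylic alcohol is fast, and the TBDPS ether withstands NBS, carbonate, periodic acid and acetalisation.

**Step 2**
Reactants: 2 tert-butyl(diphenyl){[(2E,6E)-3,7,11-trimethyldodeca-2,6,10-trien-1-yl]oxy}silane
Product: 3 (6E,10E)-3-bromo-12-{[tert-butyl(diphenyl)silyl]oxy}-2,6,10-trimethyldodeca-6,10-dien-2-ol (racemic at C3)
Conditions: NBS (1.1 equiv), THF/H2O 3:1, 0 °C
Reagents that add atoms: N-bromosuccinimide, O=C1CCC(=O)N1Br; water, O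
Why: In this van Tamelen terminal bromohydrin formation the chain coils in aqueous THF so that the terminal isopropylidene alkene is brominated and water opens the bromonium ion at the tertiary carbon; the racemic C3 center is excised in step 4.

**Step 3**
Reactants: 3 (6E,10E)-3-bromo-12-{[tert-butyl(diphenyl)silyl]oxy}-2,6,10-trimethyldodeca-6,10-dien-2-ol
Product: 4 tert-butyl{[(2E,6E)-9-(3,3-dimethyloxiran-2-yl)-3,7-dimethylnona-2,6-dien-1-yl]oxy}diphenylsilane (racemic epoxide)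
Conditions: K2CO3, MeOH, rt
Reagents that add atoms: none
Why: Intramolecular Williamson (SN2) closure of the bromohydrin alkoxide gives the epoxide and leaves the E-alkenes and the silyl ether untouched.

**Step 4**
Reactants: 4 tert-butyl{[(2E,6E)-9-(3,3-dimethyloxiran-2-yl)-3,7-dimethylnona-2,6-dien-1-yl]oxy}diphenylsilane
Product: 5 (4E,8E)-10-{[tert-butyl(diphenyl)silyl]oxy}-4,8-dimethyldeca-4,8-dienal
Conditions: H5IO6, THF/Et2O, 0 °C
Reagents that add atoms: none
Why: Periodic acid opens the epoxide to the glycol and cleaves it in the same pot (Malaprade glycol cleavage), removing the terminal carbon as acetone.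

**Step 5**
Reactants: 5 (4E,8E)-10-{[tert-butyl(diphenyl)silyl]oxy}-4,8-dimethyldeca-4,8-dienal
Product: 6 tert-butyl{[(2E,6E)-10,10-dimethoxy-3,7-dimethyldeca-2,6-dien-1-yl]oxy}diphenylsilane
Conditions: HC(OMe)3, PPTS (cat.), MeOH, rt; Et3N quench
Reagents that add atoms: trimethyl orthoformate, COC(OC)OC; methanol, CO
Why: Acid-catalysed acetalisation with orthoformate as water scavenger masks the aldehyde in a form inert to fluoride, organolithium and hydride reagents.

**Step 6**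
Reactants: 6 tert-butyl{[(2E,6E)-10,10-dimethoxy-3,7-dimethyldeca-2,6-dien-1-yl]oxy}diphenylsilane
Product: 7 (2E,6E)-10,10-dimethoxy-3,7-dimethyldeca-2,6-dien-1-ol
Conditions: TBAF, THF, 0 °C → rt; H2O work-up
Reagents that add atoms: none
Why: Fluoride-mediated desilylation frees the allylic alcohol without touching the acetal.

**Step 7**
Reactants: 7 (2E,6E)-10,10-dimethoxy-3,7-dimethyldeca-2,6-dien-1-ol
Product: 9 (2E,6E)-1-bromo-10,10-dimethoxy-3,7-dimethyldeca-2,6-diene, via allylic mesylate 8 (not isolated)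
Conditions: MsCl, Et3N, THF, −45 °C; then LiBr, THF, −45 → 0 °C
Reagents that add atoms: LiBr, [Li+].[Br-]
Why: Mesylation followed by SN2 displacement with bromide at low temperature gives the primary allylic bromide without allylic transposition or loss of E geometry.

**Step 8**
Reactants: 10 benzene-1,2,4-triol
Product: 11 1,2,4-tris(methoxymethoxy)benzene
Conditions: MOMCl, i-Pr2NEt, CH2Cl2, 0 °C → rt, under Ar
Reagents that add atoms: chloromethyl methyl ether, COCCl
Why: O-Alkylation of the three phenols (MOM protection) gives base-stable ethers that also serve as ortho-directing groups.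

**Step 9**
Reactants: 11 1,2,4-tris(methoxymethoxy)benzene
Product: 12 1-bromo-2,4,5-tris(methoxymethoxy)benzene
Conditions: NBS (1.0 equiv), MeCN, 0 °C → rt
Reagents that add atoms: N-bromosuccinimide, O=C1CCC(=O)N1Br
Why: Electrophilic aromatic bromination goes to the one position that is para to one OMOM and ortho to another and is not flanked by two substituents.

**Step 10**
Reactants: 12 1-bromo-2,4,5-tris(methoxymethoxy)benzene; 9 (2E,6E)-1-bromo-10,10-dimethoxy-3,7-dimethyldeca-2,6-diene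
Product: 15 1-[(2E,6E)-10,10-dimethoxy-3,7-dimethyldeca-2,6-dien-1-yl]-2,4,5-tris(methoxymethoxy)benzene, via aryllithium 13 (not isolated), via arylcopper 14 (not isolated)
Conditions: 12 (1.3 equiv), n-BuLi, THF, −78 °C; CuBr·SMe2, −78 → −40 °C; then 9, −78 → 0 °C
Reagents that add atoms: none
Why: Bromine–lithium exchange, transmetalation to the arylcopper and SN2 substitution at the unhindered primary allylic carbon (copper-mediated aryl–allyl coupling) join ring and chain with the E-alkene retained.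

**Step 11**
Reactants: 15 1-[(2E,6E)-10,10-dimethoxy-3,7-dimethyldeca-2,6-dien-1-yl]-2,4,5-tris(methoxymethoxy)benzene
Product: 18 3-[(2E,6E)-10,10-dimethoxy-3,7-dimethyldeca-2,6-dien-1-yl]-2,5,6-tris(methoxymethoxy)benzaldehyde, via ring-lithiated arene 16 (not isolated), via lithium hemiaminal alkoxide 17 (not isolated)
Conditions: n-BuLi, TMEDA, THF, −20 → 0 °C; DMF, 0 °C → rt; H2O
Reagents that add atoms: N,N-dimethylformamide, CN(C)C=O
Why: In this directed ortho-metalation the only ring hydrogen flanked by two chelating OMOM groups is removed, and the aryllithium is formylated by DMF.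

**Step 12**
Reactants: 18 3-[(2E,6E)-10,10-dimethoxy-3,7-dimethyldeca-2,6-dien-1-yl]-2,5,6-tris(methoxymethoxy)benzaldehyde
Product: 19 {3-[(2E,6E)-10,10-dimethoxy-3,7-dimethyldeca-2,6-dien-1-yl]-2,5,6-tris(methoxymethoxy)phenyl}methanol
Conditions: NaBH4, MeOH, 0 °C
Reagents that add atoms: none
Why: Hydride reduction parks the formyl carbon as a benzylic alcohol so that it cannot compete in the aldol step or suffer Dakin oxidation under the later peroxide conditions.

**Step 13**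
Reactants: 19 {3-[(2E,6E)-10,10-dimethoxy-3,7-dimethyldeca-2,6-dien-1-yl]-2,5,6-tris(methoxymethoxy)phenyl}methanol
Product: 20 tert-butyl({3-[(2E,6E)-10,10-dimethoxy-3,7-dimethyldeca-2,6-dien-1-yl]-2,5,6-tris(methoxymethoxy)phenyl}methoxy)diphenylsilane
Conditions: TBDPSCl, imidazole, DMF, rt
Reagents that add atoms: tert-butyl(chloro)diphenylsilane, CC(C)(C)[Si](Cl)(c1ccccc1)c1ccccc1
Why: Silyl ether protection of the primary benzylic alcohol with the robust TBDPS group survives mild acid, boron enolate, tin hydride and hydroperoxide conditions.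

**Step 14**
Reactants: 20 tert-butyl({3-[(2E,6E)-10,10-dimethoxy-3,7-dimethyldeca-2,6-dien-1-yl]-2,5,6-tris(methoxymethoxy)phenyl}methoxy)diphenylsilane
Product: 21 (4E,8E)-10-[3-({[tert-butyl(diphenyl)silyl]oxy}methyl)-2,4,5-tris(methoxymethoxy)phenyl]-4,8-dimethyldeca-4,8-dienal
Conditions: AcOH/THF/H2O 3:1:1, rt → 35 °C
Reagents that add atoms: water, O
Why: Selective acetal hydrolysis works because a dialkyl acetal of an aliphatic aldehyde is cleaved by weak aqueous acid much faster than aryl MOM ethers or a TBDPS ether.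

**Step 15**
Reactants: 21 (4E,8E)-10-[3-({[tert-butyl(diphenyl)silyl]oxy}methyl)-2,4,5-tris(methoxymethoxy)phenyl]-4,8-dimethyldeca-4,8-dienal; 22 (4S)-4-benzyl-3-propanoyl-1,3-oxazolidin-2-one
Product: 25 (4S)-4-benzyl-3-{(2S,3R,6E,10E)-12-[3-({[tert-butyl(diphenyl)silyl]oxy}methyl)-2,4,5-tris(methoxymethoxy)phenyl]-3-hydroxy-2,6,10-trimethyldodeca-6,10-dienoyl}-1,3-oxazolidin-2-one, via Z-dibutylboron enolate 23 (not isolated), via dibutylboron aldolate 24 (not isolated)
Conditions: 22 (1.3 equiv), Bu2BOTf (1.25 equiv), Et3N, CH2Cl2, 0 °C; then 21, −78 → 0 °C; pH 7 buffer, MeOH, 30% H2O2, 0 °C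
Reagents that add atoms: none
Why: In this Evans syn-aldol the Z-boron enolate reacts through a closed Zimmerman–Traxler transition state on the face away from the auxiliary benzyl group, setting 2S (kept) and 3R (removed in step 17).

**Step 16**
Reactants: 25 the aldol adduct
Product: 26 O-{(2S,3R,6E,10E)-1-[(4S)-4-benzyl-2-oxo-1,3-oxazolidin-3-yl]-12-[3-({[tert-butyl(diphenyl)silyl]oxy}methyl)-2,4,5-tris(methoxymethoxy)phenyl]-2,6,10-trimethyl-1-oxododeca-6,10-dien-3-yl} 1H-imidazole-1-carbothioate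
Conditions: 1,1'-thiocarbonyldiimidazole, DMAP (cat.), THF, 60 °C
Reagents that add atoms: 1,1'-thiocarbonyldiimidazole, S=C(n1ccnc1)n1ccnc1
Why: Thioacylation with thiocarbonyldiimidazole under near-neutral conditions turns the secondary alcohol into a radical-labile thiocarbamate without a strong base that would epimerise C2 or trigger retro-aldol.

**Step 17**
Reactants: 26 the imidazolyl thiocarbamate
Product: 27 (4S)-4-benzyl-3-{(2S,6E,10E)-12-[3-({[tert-butyl(diphenyl)silyl]oxy}methyl)-2,4,5-tris(methoxymethoxy)phenyl]-2,6,10-trimethyldodeca-6,10-dienoyl}-1,3-oxazolidin-2-one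
Conditions: Bu3SnH, AIBN (cat.), toluene, 90 °C
Reagents that add atoms: none
Why: Barton–McCombie deoxygenation replaces the C3 oxygen by hydrogen through a C3 radical that cannot cyclise onto the remote alkenes (only 4-exo or 5-endo modes) and does not involve the adjacent 2S center.

**Step 18**
Reactants: 27 the deoxygenated imide
Product: 29 (2S,6E,10E)-12-[3-({[tert-butyl(diphenyl)silyl]oxy}methyl)-2,4,5-tris(methoxymethoxy)phenyl]-2,6,10-trimethyldodeca-6,10-dienoic acid, via lithium peroxycarboxylate 28 (not isolated)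
Conditions: LiOH, 30% H2O2, THF/H2O 3:1, 0 °C; Na2SO3 (aq); 1 M HCl to pH 4, 0 °C
Reagents that add atoms: hydrogen peroxide, OO
Why: Evans auxiliary cleavage with LiOOH attacks the exocyclic carbonyl selectively and without epimerisation, and no aryl aldehyde is yet present that could undergo Dakin oxidation.

**Step 19**
Reactants: 29 the silyl-protected acid
Product: 30 (2S,6E,10E)-12-[3-(hydroxymethyl)-2,4,5-tris(methoxymethoxy)phenyl]-2,6,10-trimethyldodeca-6,10-dienoic acid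
Conditions: TBAF (3 equiv), THF, 0 °C → rt; H2O work-up
Reagents that add atoms: none
Why: Fluoride-mediated desilylation unmasks the benzylic alcohol while MOM ethers, alkenes and the carboxylate are inert.

**Step 20**
Reactants: 30 the benzylic alcohol acid
Product: 31 (2S,6E,10E)-12-[3-formyl-2,4,5-tris(methoxymethoxy)phenyl]-2,6,10-trimethyldodeca-6,10-dienoic acid
Conditions: DMP, CH2Cl2, 0 °C → rt
Reagents that add atoms: none
Why: Dess–Martin oxidation converts the benzylic alcohol to the aldehyde under near-neutral conditions that tolerate the free acid, the alkenes and the MOM ethers.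

**Step 21**
Reactants: 31 the tris-MOM aldehyde acid
Product: 32 (2S,6E,10E)-12-(3-formyl-2,4,5-trihydroxyphenyl)-2,6,10-trimethyldodeca-6,10-dienoic acid (CNP0180353.1)
Conditions: 3 M HCl (aq)/THF 1:3, degassed, under Ar, rt → 40 °C
Reagents that add atoms: none
Why: Acid-catalysed acetal hydrolysis removes the three MOM groups in an alcohol-free medium that cannot esterify the acid, and hydrogen bonding of the ortho phenol to the aldehyde disfavours chroman formation.

**Compound list**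
1 | (2E,6E)-farnesol | CC(C)=CCC/C(C)=C/CC/C(C)=C/CO | starting material
2 | tert-butyl(diphenyl){[(2E,6E)-3,7,11-trimethyldodeca-2,6,10-trien-1-yl]oxy}silane | CC(C)=CCC/C(C)=C/CC/C(C)=C/CO[Si](c1ccccc1)(c1ccccc1)C(C)(C)C | intermediate
3 | (6E,10E)-3-bromo-12-{[tert-butyl(diphenyl)silyl]oxy}-2,6,10-trimethyldodeca-6,10-dien-2-ol (racemic at C3) | CC(C)(O)C(Br)CC/C(C)=C/CC/C(C)=C/CO[Si](c1ccccc1)(c1ccccc1)C(C)(C)C | intermediate
4 | tert-butyl{[(2E,6E)-9-(3,3-dimethyloxiran-2-yl)-3,7-dimethylnona-2,6-dien-1-yl]oxy}diphenylsilane (racemic) | CC1(C)OC1CC/C(C)=C/CC/C(C)=C/CO[Si](c1ccccc1)(c1ccccc1)C(C)(C)C | intermediate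
5 | (4E,8E)-10-{[tert-butyl(diphenyl)silyl]oxy}-4,8-dimethyldeca-4,8-dienal | O=CCC/C(C)=C/CC/C(C)=C/CO[Si](c1ccccc1)(c1ccccc1)C(C)(C)C | intermediate
6 | tert-butyl{[(2E,6E)-10,10-dimethoxy-3,7-dimethyldeca-2,6-dien-1-yl]oxy}diphenylsilane | COC(OC)CC/C(C)=C/CC/C(C)=C/CO[Si](c1ccccc1)(c1ccccc1)C(C)(C)C | intermediate
7 | (2E,6E)-10,10-dimethoxy-3,7-dimethyldeca-2,6-dien-1-ol | COC(OC)CC/C(C)=C/CC/C(C)=C/CO | intermediate
8 | (2E,6E)-10,10-dimethoxy-3,7-dimethyldeca-2,6-dien-1-yl methanesulfonate (formed in situ) | COC(OC)CC/C(C)=C/CC/C(C)=C/COS(C)(=O)=O | intermediate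
9 | (2E,6E)-1-bromo-10,10-dimethoxy-3,7-dimethyldeca-2,6-diene | COC(OC)CC/C(C)=C/CC/C(C)=C/CBr | intermediate
10 | benzene-1,2,4-triol | Oc1ccc(O)c(O)c1 | starting material
11 | 1,2,4-tris(methoxymethoxy)benzene | COCOc1ccc(OCOC)c(OCOC)c1 | intermediate
12 | 1-bromo-2,4,5-tris(methoxymethoxy)benzene | COCOc1cc(OCOC)c(OCOC)cc1Br | intermediate
13 | [2,4,5-tris(methoxymethoxy)phenyl]lithium (formed in situ) | [Li]c1cc(OCOC)c(OCOC)cc1OCOC | intermediate
14 | [2,4,5-tris(methoxymethoxy)phenyl]copper (formed in situ) | [Cu]c1cc(OCOC)c(OCOC)cc1OCOC | intermediate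
15 | 1-[(2E,6E)-10,10-dimethoxy-3,7-dimethyldeca-2,6-dien-1-yl]-2,4,5-tris(methoxymethoxy)benzene | COC(OC)CC/C(C)=C/CC/C(C)=C/Cc1cc(OCOC)c(OCOC)cc1OCOC | intermediate
16 | {3-[(2E,6E)-10,10-dimethoxy-3,7-dimethyldeca-2,6-dien-1-yl]-2,5,6-tris(methoxymethoxy)phenyl}lithium (formed in situ) | COC(OC)CC/C(C)=C/CC/C(C)=C/Cc1cc(OCOC)c(OCOC)c([Li])c1OCOC | intermediate
17 | lithium {3-[(2E,6E)-10,10-dimethoxy-3,7-dimethyldeca-2,6-dien-1-yl]-2,5,6-tris(methoxymethoxy)phenyl}(dimethylamino)methanolate (formed in situ) | COC(OC)CC/C(C)=C/CC/C(C)=C/Cc1cc(OCOC)c(OCOC)c(C(O[Li])N(C)C)c1OCOC | intermediate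
18 | 3-[(2E,6E)-10,10-dimethoxy-3,7-dimethyldeca-2,6-dien-1-yl]-2,5,6-tris(methoxymethoxy)benzaldehyde | COC(OC)CC/C(C)=C/CC/C(C)=C/Cc1cc(OCOC)c(OCOC)c(C=O)c1OCOC | intermediate
19 | {3-[(2E,6E)-10,10-dimethoxy-3,7-dimethyldeca-2,6-dien-1-yl]-2,5,6-tris(methoxymethoxy)phenyl}methanol | COC(OC)CC/C(C)=C/CC/C(C)=C/Cc1cc(OCOC)c(OCOC)c(CO)c1OCOC | intermediate
20 | tert-butyl({3-[(2E,6E)-10,10-dimethoxy-3,7-dimethyldeca-2,6-dien-1-yl]-2,5,6-tris(methoxymethoxy)phenyl}methoxy)diphenylsilane | COC(OC)CC/C(C)=C/CC/C(C)=C/Cc1cc(OCOC)c(OCOC)c(CO[Si](c2ccccc2)(c2ccccc2)C(C)(C)C)c1OCOC | intermediate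
21 | (4E,8E)-10-[3-({[tert-butyl(diphenyl)silyl]oxy}methyl)-2,4,5-tris(methoxymethoxy)phenyl]-4,8-dimethyldeca-4,8-dienal | O=CCC/C(C)=C/CC/C(C)=C/Cc1cc(OCOC)c(OCOC)c(CO[Si](c2ccccc2)(c2ccccc2)C(C)(C)C)c1OCOC | intermediate
22 | (4S)-4-benzyl-3-propanoyl-1,3-oxazolidin-2-one | CCC(=O)N1C(=O)OC[C@@H]1Cc1ccccc1 | starting material
23 | (4S)-4-benzyl-3-{(1Z)-1-[(dibutylboranyl)oxy]prop-1-en-1-yl}-1,3-oxazolidin-2-one (formed in situ) | C/C=C(\OB(CCCC)CCCC)N1C(=O)OC[C@@H]1Cc1ccccc1 | intermediate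
24 | O-dibutylboranyl derivative of aldol adduct 25 at the 3R oxygen (formed in situ) | O=C(N1C(=O)OC[C@@H]1Cc1ccccc1)[C@@H](C)[C@H](OB(CCCC)CCCC)CC/C(C)=C/CC/C(C)=C/Cc1cc(OCOC)c(OCOC)c(CO[Si](c2ccccc2)(c2ccccc2)C(C)(C)C)c1OCOC | intermediate
25 | (4S)-4-benzyl-3-{(2S,3R,6E,10E)-12-[3-({[tert-butyl(diphenyl)silyl]oxy}methyl)-2,4,5-tris(methoxymethoxy)phenyl]-3-hydroxy-2,6,10-trimethyldodeca-6,10-dienoyl}-1,3-oxazolidin-2-one | O=C(N1C(=O)OC[C@@H]1Cc1ccccc1)[C@@H](C)[C@H](O)CC/C(C)=C/CC/C(C)=C/Cc1cc(OCOC)c(OCOC)c(CO[Si](c2ccccc2)(c2ccccc2)C(C)(C)C)c1OCOC | intermediate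
26 | O-{(2S,3R,6E,10E)-1-[(4S)-4-benzyl-2-oxo-1,3-oxazolidin-3-yl]-12-[3-({[tert-butyl(diphenyl)silyl]oxy}methyl)-2,4,5-tris(methoxymethoxy)phenyl]-2,6,10-trimethyl-1-oxododeca-6,10-dien-3-yl} 1H-imidazole-1-carbothioate | O=C(N1C(=O)OC[C@@H]1Cc1ccccc1)[C@@H](C)[C@H](OC(=S)n1ccnc1)CC/C(C)=C/CC/C(C)=C/Cc1cc(OCOC)c(OCOC)c(CO[Si](c2ccccc2)(c2ccccc2)C(C)(C)C)c1OCOC | intermediate
27 | (4S)-4-benzyl-3-{(2S,6E,10E)-12-[3-({[tert-butyl(diphenyl)silyl]oxy}methyl)-2,4,5-tris(methoxymethoxy)phenyl]-2,6,10-trimethyldodeca-6,10-dienoyl}-1,3-oxazolidin-2-one | O=C(N1C(=O)OC[C@@H]1Cc1ccccc1)[C@@H](C)CCC/C(C)=C/CC/C(C)=C/Cc1cc(OCOC)c(OCOC)c(CO[Si](c2ccccc2)(c2ccccc2)C(C)(C)C)c1OCOC | intermediate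
28 | lithium (2S,6E,10E)-12-[3-({[tert-butyl(diphenyl)silyl]oxy}methyl)-2,4,5-tris(methoxymethoxy)phenyl]-2,6,10-trimethyldodeca-6,10-dieneperoxoate (formed in situ) | [Li+].[O-]OC(=O)[C@@H](C)CCC/C(C)=C/CC/C(C)=C/Cc1cc(OCOC)c(OCOC)c(CO[Si](c2ccccc2)(c2ccccc2)C(C)(C)C)c1OCOC | intermediate
29 | (2S,6E,10E)-12-[3-({[tert-butyl(diphenyl)silyl]oxy}methyl)-2,4,5-tris(methoxymethoxy)phenyl]-2,6,10-trimethyldodeca-6,10-dienoic acid | OC(=O)[C@@H](C)CCC/C(C)=C/CC/C(C)=C/Cc1cc(OCOC)c(OCOC)c(CO[Si](c2ccccc2)(c2ccccc2)C(C)(C)C)c1OCOC | intermediate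
30 | (2S,6E,10E)-12-[3-(hydroxymethyl)-2,4,5-tris(methoxymethoxy)phenyl]-2,6,10-trimethyldodeca-6,10-dienoic acid | OC(=O)[C@@H](C)CCC/C(C)=C/CC/C(C)=C/Cc1cc(OCOC)c(OCOC)c(CO)c1OCOC | intermediate
31 | (2S,6E,10E)-12-[3-formyl-2,4,5-tris(methoxymethoxy)phenyl]-2,6,10-trimethyldodeca-6,10-dienoic acid | OC(=O)[C@@H](C)CCC/C(C)=C/CC/C(C)=C/Cc1cc(OCOC)c(OCOC)c(C=O)c1OCOC | intermediate
32 | (2S,6E,10E)-12-(3-formyl-2,4,5-trihydroxyphenyl)-2,6,10-trimethyldodeca-6,10-dienoic acid | C/C(=C\Cc1cc(O)c(O)c(C=O)c1O)CC/C=C(\C)CCC[C@H](C)C(=O)O | target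

**Totals**
Total step count: 21.
Longest linear sequence: 19 steps (steps 1–7, then 10–21); the arene branch (steps 8–9) joins at step 10.

**Three steps most likely to fail, with fallbacks**

Step 11 (ring lithiation beside a benzylic–allylic CH2). If deprotonation of the ArCH2–CH=C position competes, the formyl carbon is installed before the chain, with a silyl group holding the chain position. The fallback sets out from 12 and comes back at 20, replacing steps 10–13. Bromide 12 is lithiated (n-BuLi, THF, −78 °C) and quenched with Me3SiCl to give trimethyl[2,4,5-tris(methoxymethoxy)phenyl]silane F1. Directed ortho-metalation between the two flanking OMOM groups (n-BuLi, TMEDA, THF, 0 °C; DMF) gives 2,5,6-tris(methoxymethoxy)-3-(trimethylsilyl)benzaldehyde F2. NaBH4 in MeOH gives [2,5,6-tris(methoxymethoxy)-3-(trimethylsilyl)phenyl]methanol F3, and TBDPSCl/imidazole gives tert-butyl{[2,5,6-tris(methoxymethoxy)-3-(trimethylsilyl)phenyl]methoxy}diphenylsilane F4. Ipso-iododesilylation (ICl, CH2Cl2, −78 °C) gives tert-butyl{[3-iodo-2,5,6-tris(methoxymethoxy)phenyl]methoxy}diphenylsilane F5. Iodine–lithium exchange (t-BuLi, 2 equiv, THF, −78 °C), CuBr·SMe2 and bromide 9 then give 20 directly.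

Step 16 (thioacylation of the β-hydroxy imide, with step 17). If retro-aldol or β-elimination erodes the thiocarbamate, the 2S methyl center is set by auxiliary-controlled enolate methylation instead. The fallback sets out from 21 and comes back at 27. Wittig olefination of 21 with Ph3P=CHCO2Et (CH2Cl2, rt) gives ethyl (2E,6E,10E)-12-[3-({[tert-butyl(diphenyl)silyl]oxy}methyl)-2,4,5-tris(methoxymethoxy)phenyl]-6,10-dimethyldodeca-2,6,10-trienoate F6. Conjugate reduction with [(PPh3)CuH]6 (benzene, a little H2O, rt) gives ethyl (6E,10E)-12-[3-({[tert-butyl(diphenyl)silyl]oxy}methyl)-2,4,5-tris(methoxymethoxy)phenyl]-6,10-dimethyldodeca-6,10-dienoate F7. LiOH (THF/MeOH/H2O) gives (6E,10E)-12-[3-({[tert-butyl(diphenyl)silyl]oxy}methyl)-2,4,5-tris(methoxymethoxy)phenyl]-6,10-dimethyldodeca-6,10-dienoic acid F8. Activation as the mixed pivalic anhydride (PivCl, Et3N, THF, −20 °C) and acylation of (4S)-4-benzyl-1,3-oxazolidin-2-one with LiCl gives (4S)-4-benzyl-3-{(6E,10E)-12-[3-({[tert-butyl(diphenyl)silyl]oxy}methyl)-2,4,5-tris(methoxymethoxy)phenyl]-6,10-dimethyldodeca-6,10-dienoyl}-1,3-oxazolidin-2-one F9. NaN(SiMe3)2 (THF, −78 °C) then MeI methylates the chelated Z-enolate on the face away from the benzyl group and gives 27 with the same 2S configuration.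

Step 21 (global MOM removal from an acid- and air-sensitive ortho-prenyl polyphenol). If Brønsted acid causes chroman formation or stalls at partly protected stages, the acetals are removed by buffered silyl transfer instead. The fallback sets out from 31 and comes back at 32. Treatment of 31 with Me3SiOTf and 2,2'-bipyridyl (CH2Cl2, 0 °C) converts the aryl MOM ethers and the acid into trimethylsilyl (2S,6E,10E)-12-{3-formyl-2,4,5-tris[(trimethylsilyl)oxy]phenyl}-2,6,10-trimethyldodeca-6,10-dienoate F10. Stirring with degassed water at rt hydrolyses all four silyl groups and gives 32.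

**Further compounds**
F1 | step 11 | trimethyl[2,4,5-tris(methoxymethoxy)phenyl]silane | C[Si](C)(C)c1cc(OCOC)c(OCOC)cc1OCOC
F2 | step 11 | 2,5,6-tris(methoxymethoxy)-3-(trimethylsilyl)benzaldehyde | O=Cc1c(OCOC)c([Si](C)(C)C)cc(OCOC)c1OCOC
F3 | step 11 | [2,5,6-tris(methoxymethoxy)-3-(trimethylsilyl)phenyl]methanol | OCc1c(OCOC)c([Si](C)(C)C)cc(OCOC)c1OCOC
F4 | step 11 | tert-butyl{[2,5,6-tris(methoxymethoxy)-3-(trimethylsilyl)phenyl]methoxy}diphenylsilane | CC(C)(C)[Si](OCc1c(OCOC)c([Si](C)(C)C)cc(OCOC)c1OCOC)(c1ccccc1)c1ccccc1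
F5 | step 11 | tert-butyl{[3-iodo-2,5,6-tris(methoxymethoxy)phenyl]methoxy}diphenylsilane | CC(C)(C)[Si](OCc1c(OCOC)c(I)cc(OCOC)c1OCOC)(c1ccccc1)c1ccccc1
F6 | step 16 | ethyl (2E,6E,10E)-12-[3-({[tert-butyl(diphenyl)silyl]oxy}methyl)-2,4,5-tris(methoxymethoxy)phenyl]-6,10-dimethyldodeca-2,6,10-trienoate | CCOC(=O)/C=C/CC/C(C)=C/CC/C(C)=C/Cc1cc(OCOC)c(OCOC)c(CO[Si](c2ccccc2)(c2ccccc2)C(C)(C)C)c1OCOC
F7 | step 16 | ethyl (6E,10E)-12-[3-({[tert-butyl(diphenyl)silyl]oxy}methyl)-2,4,5-tris(methoxymethoxy)phenyl]-6,10-dimethyldodeca-6,10-dienoate | CCOC(=O)CCCC/C(C)=C/CC/C(C)=C/Cc1cc(OCOC)c(OCOC)c(CO[Si](c2ccccc2)(c2ccccc2)C(C)(C)C)c1OCOC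
F8 | step 16 | (6E,10E)-12-[3-({[tert-butyl(diphenyl)silyl]oxy}methyl)-2,4,5-tris(methoxymethoxy)phenyl]-6,10-dimethyldodeca-6,10-dienoic acid | OC(=O)CCCC/C(C)=C/CC/C(C)=C/Cc1cc(OCOC)c(OCOC)c(CO[Si](c2ccccc2)(c2ccccc2)C(C)(C)C)c1OCOC
F9 | step 16 | (4S)-4-benzyl-3-{(6E,10E)-12-[3-({[tert-butyl(diphenyl)silyl]oxy}methyl)-2,4,5-tris(methoxymethoxy)phenyl]-6,10-dimethyldodeca-6,10-dienoyl}-1,3-oxazolidin-2-one | O=C(CCCC/C(C)=C/CC/C(C)=C/Cc1cc(OCOC)c(OCOC)c(CO[Si](c2ccccc2)(c2ccccc2)C(C)(C)C)c1OCOC)N1C(=O)OC[C@@H]1Cc1ccccc1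
F10 | step 21 | trimethylsilyl (2S,6E,10E)-12-{3-formyl-2,4,5-tris[(trimethylsilyl)oxy]phenyl}-2,6,10-trimethyldodeca-6,10-dienoate | C[Si](C)(C)OC(=O)[C@@H](C)CCC/C(C)=C/CC/C(C)=C/Cc1cc(O[Si](C)(C)C)c(O[Si](C)(C)C)c(C=O)c1O[Si](C)(C)C
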